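**Plan**

1. Retrosynthesis: cut the enone at C(=O)–CH= (vinyllithium plus Weinreb amide), then the side chain at the first CH2–CH2 bond next to the ring (olefination, hydrogenation), and last both ring bonds C2–C3 and C6–C7 of the oxepane (O1, C2 quaternary, C3 carbinol, C6 alkylidene, C7 OCH2) in one (4+3) annulation.
2. Forward: a four-carbon vinylsilane acetal (C3–C6) and the silyl ketene acetal of the formaldehyde acetal of lactic acid (C2–O1–C7) are joined by TiCl4 to the oxepane in one flask. The C2 carboxyl is then grown into the side chain.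
3. Enabling feature: O1 lies between C7, a bare CH2 (a formaldehyde carbon), and C2, which carries a methyl and a one-carbon link (the α-carbon of lactic acid). 5-Methyl-1,3-dioxolan-4-one therefore holds C2–O1–C7 ready-made, with C2 nucleophilic as the enol silane and C7 electrophilic as an acyloxy acetal. C3 and C6, 1,4-related through C4–C5, are an acetal carbon and a vinylsilane carbon.
4. Stereochemistry: C3 comes from the bought (2R,4R)-pentane-2,4-diol acetal template (removed in step 17) and C2 is relayed from C3 in the same event. 6E comes from the vinylsilane made by trans-hydroalumination, the side-chain methyl centre from an oxazolidinone alkylation, and the enone E geometry from syn-hydrostannation.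

Key step: step 7

Assumption: racemic lactic acid is used because its stereocentre is erased in step 6, and 31 is carried on as whatever E/Z mixture forms because step 16 removes that double bond.

**Route**

Step 1
Reactants: 1 3-(trimethylsilyl)prop-2-yn-1-ol
Product: 3 (Z)-3-iodo-3-(trimethylsilyl)prop-2-en-1-ol, via cyclic alkenylalanate 2 (not isolated)
Conditions: NaAlH2(OCH2CH2OMe)2, Et2O, 0 °C to rt; then I2, THF, −78 to 0 °C
Reagents that add atoms: iodine, II
Why: Hydroxyl-directed trans-hydroalumination should place aluminum on the silicon-bearing carbon cis to CH2OH, and iodinolysis with retention should give the Z iodide that later fixes the 6E geometry (trans-hydroalumination–iodination of a propargylic alcohol).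

Step 2
Reactants: 3 (Z)-3-iodo-3-(trimethylsilyl)prop-2-en-1-ol
Product: 4 tert-butyl{[(Z)-3-iodo-3-(trimethylsilyl)prop-2-en-1-yl]oxy}diphenylsilane
Conditions: t-BuPh2SiCl, imidazole, CH2Cl2, rt
Reagents that add atoms: tert-butyl(chloro)diphenylsilane, CC(C)(C)[Si](Cl)(c1ccccc1)c1ccccc1
Why: Standard silylation of a primary alcohol gives an ether that should survive TiCl4 at low temperature, hydride, strong base and hydrogenation and is removed last.

Step 3
Reactants: 5 acrolein; 6 (2R,4R)-pentane-2,4-diol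
Product: 8 (4R,6R)-2-(2-bromoethyl)-4,6-dimethyl-1,3-dioxane, via 3-bromopropanal 7 (not isolated)
Conditions: HBr (gas), CH2Cl2, 0 °C; then 6, TsOH·H2O (cat.), rt
Reagents that add atoms: hydrogen bromide, Br
Why: Conjugate addition of HBr to acrolein followed by acid-catalysed acetalization is the usual one-flask route to 2-(2-bromoethyl)-1,3-dioxanes, and the C2-symmetric diol makes the acetal carbon non-stereogenic.

Step 4
Reactants: 8 (4R,6R)-2-(2-bromoethyl)-4,6-dimethyl-1,3-dioxane; 4 tert-butyl{[(Z)-3-iodo-3-(trimethylsilyl)prop-2-en-1-yl]oxy}diphenylsilane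
Product: 10 tert-butyl{[(E)-5-[(4R,6R)-4,6-dimethyl-1,3-dioxan-2-yl]-3-(trimethylsilyl)pent-2-en-1-yl]oxy}diphenylsilane, via alkylzinc bromide 9 (not isolated)
Conditions: Zn dust, LiCl, THF, 40 °C; then 4, Pd2(dba)3 (2.5 mol %), SPhos (10 mol %), THF, rt to 45 °C
Reagents that add atoms: none
Why: LiCl-assisted zinc insertion gives a β-acetal alkylzinc that should undergo Negishi coupling with the 1-iodo-1-silylalkene under zerovalent palladium with retention, which places the CH2CH2 chain cis to CH2O.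

Step 5
Reactants: 11 lactic acid (racemic); 12 paraformaldehyde
Product: 13 5-methyl-1,3-dioxolan-4-one
Conditions: TsOH·H2O (cat.), benzene, reflux, Dean–Stark trap
Reagents that add atoms: none
Why: Acid-catalysed acetalization of an α-hydroxy acid with formaldehyde gives the 1,3-dioxolan-4-one that ties C2, O1 and C7 into one temporary ring.

Step 6
Reactants: 13 5-methyl-1,3-dioxolan-4-one
Product: 15 tert-butyldimethyl[(5-methyl-1,3-dioxol-4-yl)oxy]silane, via lithium enolate 14 (not isolated)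
Conditions: LiN(i-Pr)2, THF, −78 °C; then t-BuMe2SiCl, DMPU, −78 °C to rt; distillation
Reagents that add atoms: tert-butyl(chloro)dimethylsilane, CC(C)(C)[Si](C)(C)Cl
Why: Enolization and O-silylation of the lactone should give the cyclic silyl ketene acetal, whose geometry is fixed by the ring (methyl cis to the silyloxy group).

Step 7
Reactants: 10 tert-butyl{[(E)-5-[(4R,6R)-4,6-dimethyl-1,3-dioxan-2-yl]-3-(trimethylsilyl)pent-2-en-1-yl]oxy}diphenylsilane; 15 tert-butyldimethyl[(5-methyl-1,3-dioxol-4-yl)oxy]silane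
Product: 18 (2R,3R,6E)-6-{2-[(tert-butyldiphenylsilyl)oxy]ethylidene}-3-{[(2R,4R)-4-hydroxypentan-2-yl]oxy}-2-methyloxepane-2-carboxylic acid, via dioxolanone adduct 16 (not isolated), via methyleneoxonium ion 17 (not isolated)
Conditions: 10, TiCl4 (2.5 equiv), 2,6-di-tert-butyl-4-methylpyridine (0.3 equiv), CH2Cl2, −78 °C; then 15 (1.2 equiv), 1 h; dilution with CH2Cl2 to 0.01 M, −78 to −30 °C; aqueous work-up at pH 3
Reagents that add atoms: none
Why: Proposed new method: TiCl4 opens the dioxane acetal of 10 at the C–O bond beside the axial methyl and the ketene acetal carbon of 15 (the future C2) attacks the acetal carbon (the future C3) with inversion; chloride then takes the silyl group to leave dioxolanone 16, and on warming TiCl4 held by the lactone carbonyl ionizes the O–CH2–O–C(=O) unit to the methyleneoxonium carboxylate 17, whose CH2 (the future C7) is captured by the silicon-bearing vinylsilane carbon (the future C6) with loss of Me3SiCl. The closest known reaction types are the Mukaiyama aldol–Prins cascade, the Lewis-acid coupling of chiral 1,3-dioxane acetal templates with silyl ketene acetals, the Lewis-acid substitution of 1,3-dioxolan-4-ones at the acetal carbon by π-nucleophiles and the acetal-initiated cyclization of vinylsilanes to alkylidene oxacycles; what is new is their union in one flask into a (4+3) annulation. The oxepane should close by 7-endo-trig attack on the C7=O1 oxocarbenium with the vinylsilane double bond exocyclic to the new ring, and no other ring is formed. C3 is controlled by the (4R,6R)-dimethyldioxane template (attack anti to the titanium-bound oxygen gives 3R), C2 by an open antiperiplanar transition state in which the C4 chain of the electrophile lies over the ring oxygen of the planar dioxole and not over its methyl (methyl cis to the C3 oxygen), and the 6E geometry by stereoretentive ipso-substitution of silicon. The step needs the C7 cation to be taken by C6 and not by the C3 oxygen (which would give a 1,3-dioxolane and then a tetrahydropyran) or by unreacted 15; the first is secured because the C3 oxygen is already a dialkyl ether, the second by using 15 in slight excess only, by the temperature gap between acetal opening (−78 °C) and acyloxymethyl ether ionization (about −30 °C) and by dilution before warming.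

Step 8
Reactants: 18 (2R,3R,6E)-6-{2-[(tert-butyldiphenylsilyl)oxy]ethylidene}-3-{[(2R,4R)-4-hydroxypentan-2-yl]oxy}-2-methyloxepane-2-carboxylic acid
Product: 19 (2R,4R)-4-{[(2S,3R,6E)-6-{2-[(tert-butyldiphenylsilyl)oxy]ethylidene}-2-(hydroxymethyl)-2-methyloxepan-3-yl]oxy}pentan-2-ol
Conditions: LiAlH4, THF, 0 °C to rt
Reagents that add atoms: none
Why: LiAlH4 should reduce the hindered carboxylic acid to the primary alcohol without touching the silyl ether, the alkene or either stereocentre.

Step 9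
Reactants: 19 (2R,4R)-4-{[(2S,3R,6E)-6-{2-[(tert-butyldiphenylsilyl)oxy]ethylidene}-2-(hydroxymethyl)-2-methyloxepan-3-yl]oxy}pentan-2-ol
Product: 20 (2R,3R,6E)-6-{2-[(tert-butyldiphenylsilyl)oxy]ethylidene}-3-{[(2R,4R)-4-hydroxypentan-2-yl]oxy}-2-methyloxepane-2-carbaldehyde
Conditions: TEMPO (10 mol %), PhI(OAc)2, CH2Cl2, rt
Reagents that add atoms: none
Why: Oxoammonium oxidation is selective for primary over secondary alcohols, so the non-enolizable aldehyde should form while the auxiliary hydroxyl stays and the C3 oxygen remains an ether (no retro-aldol path).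

Step 10
Reactants: 21 (S)-4-benzyl-3-propanoyl-1,3-oxazolidin-2-one; 22 allyl iodide
Product: 24 (S)-4-benzyl-3-[(R)-2-methylpent-4-enoyl]-1,3-oxazolidin-2-one, via sodium enolate 23 (not isolated)
Conditions: NaN(SiMe3)2, THF, −78 °C; then allyl iodide, −78 to −40 °C
Reagents that add atoms: none
Why: Evans alkylation: the chelated Z enolate should be allylated on the face away from the benzyl group, which sets the R methyl centre of the side chain.

Step 11
Reactants: 24 (S)-4-benzyl-3-[(R)-2-methylpent-4-enoyl]-1,3-oxazolidin-2-one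
Product: 25 (R)-N-methoxy-N,2-dimethylpent-4-enamide
Conditions: MeNHOMe·HCl, AlMe3, CH2Cl2, 0 °C to rt
Reagents that add atoms: N,O-dimethylhydroxylamine hydrochloride, CNOC.Cl
Why: Aluminum amide transamination cleaves the auxiliary directly to the Weinreb amide without epimerization of the α-centre.

Step 12
Reactants: 25 (R)-N-methoxy-N,2-dimethylpent-4-enamide
Product: 27 (R)-4-hydroxy-N-methoxy-N,2-dimethylbutanamide, via aldehyde 26 (not isolated)
Conditions: O3, CH2Cl2/MeOH, −78 °C; then NaBH4, −78 to 0 °C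
Reagents that add atoms: ozone, [O-][O+]=O
Why: Ozonolysis with reductive borohydride work-up shortens the allyl group to a hydroxyethyl group, and the Weinreb amide is inert to NaBH4 at low temperature.

Step 13
Reactants: 27 (R)-4-hydroxy-N-methoxy-N,2-dimethylbutanamide
Product: 28 (R)-N-methoxy-N,2-dimethyl-4-[(1-phenyl-1H-tetrazol-5-yl)sulfanyl]butanamide
Conditions: 1-phenyl-1H-tetrazole-5-thiol, PPh3, DIAD, THF, 0 °C to rt
Reagents that add atoms: 1-phenyl-1H-tetrazole-5-thiol, Sc1nnnn1-c1ccccc1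
Why: Mitsunobu thioetherification of the primary alcohol is fast and should outrun lactonization of the γ-hydroxy amide.

Step 14
Reactants: 28 (R)-N-methoxy-N,2-dimethyl-4-[(1-phenyl-1H-tetrazol-5-yl)sulfanyl]butanamide
Product: 29 (R)-N-methoxy-N,2-dimethyl-4-[(1-phenyl-1H-tetrazol-5-yl)sulfonyl]butanamide
Conditions: (NH4)6Mo7O24·4H2O (cat.), 30% H2O2, EtOH, 0 °C to rt
Reagents that add atoms: hydrogen peroxide, OO
Why: Molybdate-catalysed peroxide oxidation of the tetrazolyl sulfide to the sulfone is the standard entry to Julia–Kocienski reagents and leaves the amide untouched.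

Step 15
Reactants: 20 (2R,3R,6E)-6-{2-[(tert-butyldiphenylsilyl)oxy]ethylidene}-3-{[(2R,4R)-4-hydroxypentan-2-yl]oxy}-2-methyloxepane-2-carbaldehyde; 29 (R)-N-methoxy-N,2-dimethyl-4-[(1-phenyl-1H-tetrazol-5-yl)sulfonyl]butanamide
Product: 31 (2R,4E)-5-[(2S,3R,6E)-6-{2-[(tert-butyldiphenylsilyl)oxy]ethylidene}-3-{[(2R,4R)-4-hydroxypentan-2-yl]oxy}-2-methyloxepan-2-yl]-N-methoxy-N,2-dimethylpent-4-enamide, via potassium sulfonyl carbanion 30 (not isolated)
Conditions: 29 (2.5 equiv), KN(SiMe3)2 (2.4 equiv), DME, −60 °C; then 20, −60 °C to rt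
Reagents that add atoms: none
Why: Julia–Kocienski olefination should join the whole side-chain carbon skeleton to the non-enolizable aldehyde; one equivalent of carbanion is spent on the auxiliary hydroxyl, and the amide α-proton is far less acidic than the sulfone α-protons.

Step 16
Reactants: 31 (2R,4E)-5-[(2S,3R,6E)-6-{2-[(tert-butyldiphenylsilyl)oxy]ethylidene}-3-{[(2R,4R)-4-hydroxypentan-2-yl]oxy}-2-methyloxepan-2-yl]-N-methoxy-N,2-dimethylpent-4-enamide
Product: 32 (2R)-5-[(2S,3R,6E)-6-{2-[(tert-butyldiphenylsilyl)oxy]ethylidene}-3-{[(2R,4R)-4-hydroxypentan-2-yl]oxy}-2-methyloxepan-2-yl]-N-methoxy-N,2-dimethylpentanamide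
Conditions: H2 (1 atm), RhCl(PPh3)3 (10 mol %), benzene/EtOH, rt
Reagents that add atoms: none
Why: Homogeneous hydrogenation with RhCl(PPh3)3 reduces 1,2-disubstituted alkenes far faster than trisubstituted ones, so the chain alkene should be saturated while the exocyclic alkene is kept.

Step 17
Reactants: 32 (2R)-5-[(2S,3R,6E)-6-{2-[(tert-butyldiphenylsilyl)oxy]ethylidene}-3-{[(2R,4R)-4-hydroxypentan-2-yl]oxy}-2-methyloxepan-2-yl]-N-methoxy-N,2-dimethylpentanamide
Product: 34 (2R)-5-[(2S,3R,6E)-6-{2-[(tert-butyldiphenylsilyl)oxy]ethylidene}-3-hydroxy-2-methyloxepan-2-yl]-N-methoxy-N,2-dimethylpentanamide, via ketone 33 (not isolated)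
Conditions: (COCl)2, DMSO, CH2Cl2, −78 °C; Et3N, −78 to 0 °C; then crude ketone, K2CO3, MeOH, rt
Reagents that add atoms: none
Why: Swern oxidation of the only free hydroxyl gives a β-alkoxy ketone that should lose the C3 alkoxide by E1cB elimination under mild base, which is the standard removal of this acetal template and does not touch the C3–O bond.

Step 18
Reactants: 35 2-methylbut-3-yn-2-ol
Product: 36 (E)-2-methyl-4-(tributylstannyl)but-3-en-2-ol
Conditions: Bu3SnH, PdCl2(PPh3)2 (2 mol %), THF, 0 °C to rt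
Reagents that add atoms: tributylstannane, CCCC[SnH](CCCC)CCCC
Why: Palladium-catalysed syn-hydrostannation of the terminal alkyne should put tin on the terminal carbon, away from the tertiary carbinol, and give the E alkenylstannane.

Step 19
Reactants: 34 (2R)-5-[(2S,3R,6E)-6-{2-[(tert-butyldiphenylsilyl)oxy]ethylidene}-3-hydroxy-2-methyloxepan-2-yl]-N-methoxy-N,2-dimethylpentanamide; 36 (E)-2-methyl-4-(tributylstannyl)but-3-en-2-ol
Product: 38 (3E,6R)-9-[(2S,3R,6E)-6-{2-[(tert-butyldiphenylsilyl)oxy]ethylidene}-3-hydroxy-2-methyloxepan-2-yl]-2-hydroxy-2,6-dimethylnon-3-en-5-one, via dilithio reagent 37 (not isolated)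
Conditions: 36 (3.3 equiv), n-BuLi (6.6 equiv), THF, −78 to −40 °C; then 34, −78 to −30 °C; aqueous NH4Cl
Reagents that add atoms: none
Why: Tin–lithium exchange with retention gives the E alkenyllithium, whose addition to the Weinreb amide stops at the chelated tetrahedral adduct (Weinreb ketone synthesis), so the E enone should form on work-up with the α-methyl centre intact.

Step 20
Reactants: 38 (3E,6R)-9-[(2S,3R,6E)-6-{2-[(tert-butyldiphenylsilyl)oxy]ethylidene}-3-hydroxy-2-methyloxepan-2-yl]-2-hydroxy-2,6-dimethylnon-3-en-5-one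
Product: 39 (3E,6R)-2-hydroxy-9-[(2S,3R,6E)-3-hydroxy-6-(2-hydroxyethylidene)-2-methyloxepan-2-yl]-2,6-dimethylnon-3-en-5-one
Conditions: Bu4NF, AcOH (1:1), THF, 0 °C to rt
Reagents that add atoms: none
Why: Acetic-acid-buffered fluoride should cleave the primary silyl ether without epimerizing the α-methyl ketone or disturbing the allylic alcohols.

**Compound list**

1 | 3-(trimethylsilyl)prop-2-yn-1-ol | C[Si](C)(C)C#CCO | starting material
2 | sodium cyclic alkenylalanate from trans-hydroalumination of 1 (aluminum bound to the silyl-bearing carbon and to the alkoxide oxygen, two 2-methoxyethoxy ligands) | [Na+].C[Si](C)(C)C1=CCO[Al-]1(OCCOC)OCCOC | intermediate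
3 | (Z)-3-iodo-3-(trimethylsilyl)prop-2-en-1-ol | OC/C=C(/[Si](C)(C)C)I | intermediate
4 | tert-butyl{[(Z)-3-iodo-3-(trimethylsilyl)prop-2-en-1-yl]oxy}diphenylsilane | CC(C)(C)[Si](c1ccccc1)(c1ccccc1)OC/C=C(/[Si](C)(C)C)I | intermediate
5 | acrolein | C=CC=O | starting material
6 | (2R,4R)-pentane-2,4-diol | C[C@@H](O)C[C@@H](C)O | starting material
7 | 3-bromopropanal | BrCCC=O | intermediate
8 | (4R,6R)-2-(2-bromoethyl)-4,6-dimethyl-1,3-dioxane | C[C@@H]1C[C@@H](C)OC(CCBr)O1 | intermediate
9 | {2-[(4R,6R)-4,6-dimethyl-1,3-dioxan-2-yl]ethyl}zinc bromide | C[C@@H]1C[C@@H](C)OC(CC[Zn]Br)O1 | intermediate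
10 | tert-butyl{[(E)-5-[(4R,6R)-4,6-dimethyl-1,3-dioxan-2-yl]-3-(trimethylsilyl)pent-2-en-1-yl]oxy}diphenylsilane | C[C@@H]1C[C@@H](C)OC(CC/C(=C\CO[Si](c2ccccc2)(c2ccccc2)C(C)(C)C)[Si](C)(C)C)O1 | intermediate
11 | lactic acid (racemic) | CC(O)C(=O)O | starting material
12 | paraformaldehyde (formaldehyde unit shown) | C=O | starting material
13 | 5-methyl-1,3-dioxolan-4-one (racemic) | CC1OCOC1=O | intermediate
14 | lithium 5-methyl-1,3-dioxol-4-olate | [Li+].CC1=C([O-])OCO1 | intermediate
15 | tert-butyldimethyl[(5-methyl-1,3-dioxol-4-yl)oxy]silane | CC1=C(O[Si](C)(C)C(C)(C)C)OCO1 | intermediate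
16 | trichlorotitanium (TiCl3) alkoxide of (5R)-5-[(1R,4E)-6-[(tert-butyldiphenylsilyl)oxy]-1-{[(2R,4R)-4-hydroxypentan-2-yl]oxy}-4-(trimethylsilyl)hex-4-en-1-yl]-5-methyl-1,3-dioxolan-4-one | O=C1OCO[C@]1(C)[C@@H](CC/C(=C\CO[Si](c2ccccc2)(c2ccccc2)C(C)(C)C)[Si](C)(C)C)O[C@H](C)C[C@@H](C)O[Ti](Cl)(Cl)Cl | intermediate
17 | methyleneoxonium carboxylate formed from 16 by opening of the dioxolanone (carboxylate held by titanium) | C=[O+][C@@](C)(C(=O)[O-])[C@@H](CC/C(=C\CO[Si](c1ccccc1)(c1ccccc1)C(C)(C)C)[Si](C)(C)C)O[C@H](C)C[C@@H](C)O[Ti](Cl)(Cl)Cl | intermediate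
18 | (2R,3R,6E)-6-{2-[(tert-butyldiphenylsilyl)oxy]ethylidene}-3-{[(2R,4R)-4-hydroxypentan-2-yl]oxy}-2-methyloxepane-2-carboxylic acid | OC(=O)[C@]1(C)OC/C(=C/CO[Si](c2ccccc2)(c2ccccc2)C(C)(C)C)CC[C@H]1O[C@H](C)C[C@@H](C)O | intermediate
19 | (2R,4R)-4-{[(2S,3R,6E)-6-{2-[(tert-butyldiphenylsilyl)oxy]ethylidene}-2-(hydroxymethyl)-2-methyloxepan-3-yl]oxy}pentan-2-ol | OC[C@]1(C)OC/C(=C/CO[Si](c2ccccc2)(c2ccccc2)C(C)(C)C)CC[C@H]1O[C@H](C)C[C@@H](C)O | intermediate
20 | (2R,3R,6E)-6-{2-[(tert-butyldiphenylsilyl)oxy]ethylidene}-3-{[(2R,4R)-4-hydroxypentan-2-yl]oxy}-2-methyloxepane-2-carbaldehyde | O=C[C@]1(C)OC/C(=C/CO[Si](c2ccccc2)(c2ccccc2)C(C)(C)C)CC[C@H]1O[C@H](C)C[C@@H](C)O | intermediate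
21 | (S)-4-benzyl-3-propanoyl-1,3-oxazolidin-2-one | CCC(=O)N1[C@@H](Cc2ccccc2)COC1=O | starting material
22 | allyl iodide | C=CCI | starting material
23 | sodium (Z)-enolate of 21 | [Na+].C/C=C(\[O-])N1[C@@H](Cc2ccccc2)COC1=O | intermediate
24 | (S)-4-benzyl-3-[(R)-2-methylpent-4-enoyl]-1,3-oxazolidin-2-one | C=CC[C@@H](C)C(=O)N1[C@@H](Cc2ccccc2)COC1=O | intermediate
25 | (R)-N-methoxy-N,2-dimethylpent-4-enamide | C=CC[C@@H](C)C(=O)N(C)OC | intermediate
26 | (R)-N-methoxy-N,2-dimethyl-4-oxobutanamide | O=CC[C@@H](C)C(=O)N(C)OC | intermediate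
27 | (R)-4-hydroxy-N-methoxy-N,2-dimethylbutanamide | OCC[C@@H](C)C(=O)N(C)OC | intermediate
28 | (R)-N-methoxy-N,2-dimethyl-4-[(1-phenyl-1H-tetrazol-5-yl)sulfanyl]butanamide | CON(C)C(=O)[C@H](C)CCSc1nnnn1-c1ccccc1 | intermediate
29 | (R)-N-methoxy-N,2-dimethyl-4-[(1-phenyl-1H-tetrazol-5-yl)sulfonyl]butanamide | CON(C)C(=O)[C@H](C)CCS(=O)(=O)c1nnnn1-c1ccccc1 | intermediate
30 | potassium α-sulfonyl carbanion of 29 | [K+].CON(C)C(=O)[C@H](C)C[CH-]S(=O)(=O)c1nnnn1-c1ccccc1 | intermediate
31 | (2R,4E)-5-[(2S,3R,6E)-6-{2-[(tert-butyldiphenylsilyl)oxy]ethylidene}-3-{[(2R,4R)-4-hydroxypentan-2-yl]oxy}-2-methyloxepan-2-yl]-N-methoxy-N,2-dimethylpent-4-enamide | CON(C)C(=O)[C@H](C)C/C=C/[C@]1(C)OC/C(=C/CO[Si](c2ccccc2)(c2ccccc2)C(C)(C)C)CC[C@H]1O[C@H](C)C[C@@H](C)O | intermediate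
32 | (2R)-5-[(2S,3R,6E)-6-{2-[(tert-butyldiphenylsilyl)oxy]ethylidene}-3-{[(2R,4R)-4-hydroxypentan-2-yl]oxy}-2-methyloxepan-2-yl]-N-methoxy-N,2-dimethylpentanamide | CON(C)C(=O)[C@H](C)CCC[C@]1(C)OC/C(=C/CO[Si](c2ccccc2)(c2ccccc2)C(C)(C)C)CC[C@H]1O[C@H](C)C[C@@H](C)O | intermediate
33 | (2R)-5-[(2S,3R,6E)-6-{2-[(tert-butyldiphenylsilyl)oxy]ethylidene}-2-methyl-3-{[(2R)-4-oxopentan-2-yl]oxy}oxepan-2-yl]-N-methoxy-N,2-dimethylpentanamide | CON(C)C(=O)[C@H](C)CCC[C@]1(C)OC/C(=C/CO[Si](c2ccccc2)(c2ccccc2)C(C)(C)C)CC[C@H]1O[C@H](C)CC(C)=O | intermediate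
34 | (2R)-5-[(2S,3R,6E)-6-{2-[(tert-butyldiphenylsilyl)oxy]ethylidene}-3-hydroxy-2-methyloxepan-2-yl]-N-methoxy-N,2-dimethylpentanamide | CON(C)C(=O)[C@H](C)CCC[C@]1(C)OC/C(=C/CO[Si](c2ccccc2)(c2ccccc2)C(C)(C)C)CC[C@H]1O | intermediate
35 | 2-methylbut-3-yn-2-ol | C#CC(C)(C)O | starting material
36 | (E)-2-methyl-4-(tributylstannyl)but-3-en-2-ol | CCCC[Sn](CCCC)(CCCC)/C=C/C(C)(C)O | intermediate
37 | lithium (E)-4-lithio-2-methylbut-3-en-2-olate | [Li]/C=C/C(C)(C)O[Li] | intermediate
38 | (3E,6R)-9-[(2S,3R,6E)-6-{2-[(tert-butyldiphenylsilyl)oxy]ethylidene}-3-hydroxy-2-methyloxepan-2-yl]-2-hydroxy-2,6-dimethylnon-3-en-5-one | CC(C)(O)/C=C/C(=O)[C@H](C)CCC[C@]1(C)OC/C(=C/CO[Si](c2ccccc2)(c2ccccc2)C(C)(C)C)CC[C@H]1O | intermediate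
39 | (3E,6R)-2-hydroxy-9-[(2S,3R,6E)-3-hydroxy-6-(2-hydroxyethylidene)-2-methyloxepan-2-yl]-2,6-dimethylnon-3-en-5-one | C[C@H](CCC[C@]1(C)OC/C(=C/CO)CC[C@H]1O)C(=O)/C=C/C(C)(C)O | target

**Step count**

Total: 20 steps. Longest linear sequence: 11 steps (1, 2, 4, 7, 8, 9, 15, 16, 17, 19, 20).

**Steps most likely to fail**

Step 7 (proposed new method). What may go wrong: the methyleneoxonium ion may be intercepted by unreacted silyl ketene acetal or by chloride before the seven-membered ring closes; facial selectivity at C2 may be poor in the open transition state; and C3 selectivity may erode if the acetal opens through a loose ion pair. Fallback with known reactions only, from 10 back to 19: the two bonds are made in two separate operations with an open-chain lactate. Methyl lactate is protected with MEMCl/i-Pr2NEt to methyl 2-[(2-methoxyethoxy)methoxy]propanoate F1 and enolized and silylated (LiN(i-Pr)2, t-BuMe2SiCl) to its silyl ketene acetal F2. TiCl4-mediated coupling of F2 with acetal 10 at −78 °C (chiral acetal template coupling) should give the open-chain ester F3 with the C2–C3 bond in place; C2 epimers would be separated here. SnCl4 at −20 °C then ionizes the MEM ether and the vinylsilane closes the ring (acetal-initiated vinylsilane cyclization) to the oxepane ester F4, and LiAlH4 reduces F4 to diol 19.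

Step 15. What may go wrong: slow addition of the sulfonyl carbanion to the hindered α-quaternary aldehyde, with competing self-condensation of the sulfone and base-induced epimerization of the amide α-centre. Fallback from 20 back to 31: Wittig methylenation (Ph3P=CH2, THF) gives the vinyl oxepane F5, and olefin cross-metathesis of F5 with an excess of pentenamide 25 (second-generation Hoveyda–Grubbs catalyst, CH2Cl2, 40 °C) gives 31 without any carbanion chemistry at the side-chain stereocentre.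

Step 16. What may go wrong: the hindered chain alkene next to the quaternary carbon may reduce too slowly, so that forcing the reaction causes over-reduction or migration of the exocyclic trisubstituted alkene. Fallback from 20 back to 32, with no alkene to reduce: the vinyl oxepane F5 (see step 15) is hydroborated with 9-BBN and oxidized (NaBO3) to the primary alcohol F6, which is converted into the iodide F7 (I2, PPh3, imidazole). Alkyl–alkyl Negishi coupling (Pd2(dba)3, tricyclopentylphosphine, N-methylimidazole, THF/NMP) of F7 with the zinc reagent F8, made from commercial methyl (S)-3-bromo-2-methylpropanoate and zinc, gives the methyl ester F9, and MeNHOMe·HCl/i-PrMgCl converts F9 into Weinreb amide 32.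

**Further compounds**

F1 | step 7 | methyl 2-[(2-methoxyethoxy)methoxy]propanoate (racemic) | COCCOCOC(C)C(=O)OC
F2 | step 7 | (Z)-tert-butyl({1-methoxy-2-[(2-methoxyethoxy)methoxy]prop-1-en-1-yl}oxy)dimethylsilane | C/C(OCOCCOC)=C(\OC)O[Si](C)(C)C(C)(C)C
F3 | step 7 | methyl (2R,3R,6E)-8-[(tert-butyldiphenylsilyl)oxy]-3-{[(2R,4R)-4-hydroxypentan-2-yl]oxy}-2-[(2-methoxyethoxy)methoxy]-2-methyl-6-(trimethylsilyl)oct-6-enoate | COC(=O)[C@](C)(OCOCCOC)[C@@H](CC/C(=C\CO[Si](c1ccccc1)(c1ccccc1)C(C)(C)C)[Si](C)(C)C)O[C@H](C)C[C@@H](C)O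
F4 | step 7 | methyl (2R,3R,6E)-6-{2-[(tert-butyldiphenylsilyl)oxy]ethylidene}-3-{[(2R,4R)-4-hydroxypentan-2-yl]oxy}-2-methyloxepane-2-carboxylate | COC(=O)[C@]1(C)OC/C(=C/CO[Si](c2ccccc2)(c2ccccc2)C(C)(C)C)CC[C@H]1O[C@H](C)C[C@@H](C)O
F5 | step 15 | (2R,4R)-4-{[(2S,3R,6E)-6-{2-[(tert-butyldiphenylsilyl)oxy]ethylidene}-2-ethenyl-2-methyloxepan-3-yl]oxy}pentan-2-ol | C=C[C@]1(C)OC/C(=C/CO[Si](c2ccccc2)(c2ccccc2)C(C)(C)C)CC[C@H]1O[C@H](C)C[C@@H](C)O
F6 | step 16 | (2R,4R)-4-{[(2S,3R,6E)-6-{2-[(tert-butyldiphenylsilyl)oxy]ethylidene}-2-(2-hydroxyethyl)-2-methyloxepan-3-yl]oxy}pentan-2-ol | OCC[C@]1(C)OC/C(=C/CO[Si](c2ccccc2)(c2ccccc2)C(C)(C)C)CC[C@H]1O[C@H](C)C[C@@H](C)O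
F7 | step 16 | (2R,4R)-4-{[(2S,3R,6E)-6-{2-[(tert-butyldiphenylsilyl)oxy]ethylidene}-2-(2-iodoethyl)-2-methyloxepan-3-yl]oxy}pentan-2-ol | ICC[C@]1(C)OC/C(=C/CO[Si](c2ccccc2)(c2ccccc2)C(C)(C)C)CC[C@H]1O[C@H](C)C[C@@H](C)O
F8 | step 16 | [(2S)-3-methoxy-2-methyl-3-oxopropyl]zinc bromide | COC(=O)[C@H](C)C[Zn]Br
F9 | step 16 | methyl (2R)-5-[(2S,3R,6E)-6-{2-[(tert-butyldiphenylsilyl)oxy]ethylidene}-3-{[(2R,4R)-4-hydroxypentan-2-yl]oxy}-2-methyloxepan-2-yl]-2-methylpentanoate | COC(=O)[C@H](C)CCC[C@]1(C)OC/C(=C/CO[Si](c2ccccc2)(c2ccccc2)C(C)(C)C)CC[C@H]1O[C@H](C)C[C@@H](C)O
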